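Both pyran rings are disconnected at C4–C4a and O1–C2, back to a bis(phloroglucinol)methane and two molecules of cinnamyl alcohol. In one operation a chiral confined Brønsted acid effects Friedel–Crafts C-cinnamylation at C4a and enantioselective 6-endo hydroalkoxylation of the resulting styrene by the neighbouring phenol O1, closing each dihydropyran and setting both (S)-C2 centres. The step exploits the 5,7,8a-trioxygenated aromatic ring of each flavan, whose C4a lies between the C5–OMe and the C8a–OH carbons and is its innate nucleophilic site. The precursor is an open diarylmethane in which bromine blocks C6 of the 8-linked flavan and C8 of the 6-linked flavan; the bromines are removed last.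

Key step: step 6

Assumption: 2,6-dihydroxy-4-methoxybenzaldehyde (6) is taken as a purchasable building block, and the sense of induction of the chiral acid in step 6 has to be assigned by screening both catalyst enantiomers.

Step 1
Reactants: 1 5-methoxybenzene-1,3-diol (5-methoxyresorcinol)
Product: 2 1-methoxy-3,5-bis(methoxymethoxy)benzene
Conditions: MOMCl (2.5 equiv), i-Pr2NEt (3 equiv), CH2Cl2, 0 °C to rt
Reagents that add atoms: chloromethyl methyl ether (MOMCl), COCCl
Why: O-alkylation of both phenols with the hard electrophile MOMCl (acetal protection) gives the bis-MOM ether, whose two OCH2OMe groups will direct the metalation.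

Step 2
Reactants: 2 1-methoxy-3,5-bis(methoxymethoxy)benzene
Product: 4 2-bromo-5-methoxy-1,3-bis(methoxymethoxy)benzene, via aryllithium 3 (not isolated)
Conditions: n-BuLi, THF, 0 °C; then BrCl2C–CCl2Br, −78 °C to rt
Reagents that add atoms: 1,2-dibromo-1,1,2,2-tetrachloroethane, BrC(Cl)(Cl)C(Cl)(Cl)Br (Br of 4); n-butyllithium, [Li]CCCC (Li of intermediate 3 only)
Why: Directed ortho-metalation removes the proton between the two chelating OCH2OMe groups (better coordinated and more acidic than the sites next to OMe), and the aryllithium is brominated by halogen transfer from the polyhaloethane.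

Step 3
Reactants: 4 2-bromo-5-methoxy-1,3-bis(methoxymethoxy)benzene
Product: 5 2-bromo-5-methoxybenzene-1,3-diol
Conditions: HCl (cat., 3 M aq.), MeOH, 50 °C
Reagents that add atoms: none
Why: Acid-catalysed acetal methanolysis (MOM cleavage) frees both phenols while methanol traps the formaldehyde equivalent as dimethoxymethane, so that it cannot bridge the electron-rich ring.

Step 4
Reactants: 6 2,6-dihydroxy-4-methoxybenzaldehyde
Product: 7 3-bromo-2,6-dihydroxy-4-methoxybenzaldehyde
Conditions: NBS (1.0 equiv), MeCN, −20 °C to 0 °C
Reagents that add atoms: N-bromosuccinimide (NBS), O=C1CCC(=O)N1Br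
Why: Electrophilic aromatic bromination occurs at one of the two equivalent positions ortho to OMe and OH, and the formyl group together with the first bromine should slow a second substitution enough for one equivalent of NBS to stop at the monobromide.

Step 5
Reactants: 7 3-bromo-2,6-dihydroxy-4-methoxybenzaldehyde; 5 2-bromo-5-methoxybenzene-1,3-diol (4 equiv, excess recovered)
Product: 9 4-bromo-2-[(3-bromo-2,4-dihydroxy-6-methoxyphenyl)methyl]-5-methoxybenzene-1,3-diol, via benzylic alcohol 8 (not isolated)
Conditions: NaBH4, THF/MeOH, 0 °C; then AcOH, 5 (4 equiv), CH2Cl2, 0 °C to rt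
Reagents that add atoms: none
Why: Borohydride reduction gives the o-hydroxybenzylic alcohol 8, which on acidification ionises to an o-quinone methide/benzylic cation that is captured at C4 of excess 5 (Friedel–Crafts benzylation), and since C4 and C6 of 5 are equivalent and C2 carries bromine only one constitution can form.

Step 6
Reactants: 9 4-bromo-2-[(3-bromo-2,4-dihydroxy-6-methoxyphenyl)methyl]-5-methoxybenzene-1,3-diol; 10 (E)-3-phenylprop-2-en-1-ol (cinnamyl alcohol, 2.5 equiv)
Product: 12 (2S)-6-bromo-8-{[(2S)-8-bromo-7-hydroxy-5-methoxy-2-phenyl-3,4-dihydro-2H-chromen-6-yl]methyl}-5-methoxy-2-phenyl-3,4-dihydro-2H-chromen-7-ol, via bis(C-cinnamyl) diarylmethane 11 (not isolated)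
Conditions: chiral BINOL-derived imidodiphosphorimidate (IDPi) Brønsted acid (10 mol%), 5 Å molecular sieves, CHCl3, rt to 50 °C
Reagents that add atoms: none
Why: Proposed new method: the strong chiral acid ionises cinnamyl alcohol to the cinnamyl cation, which alkylates the only free aromatic CH of each ring through its unsubstituted terminus (Friedel–Crafts allylation, giving 11), and then protonates each styrene at C3 so that the adjacent phenol oxygen adds to the benzylic carbon C2 within the chiral ion pair. The closest known reaction types are the racemic acid-catalysed one-pot Friedel–Crafts allylation/hydroalkoxylation of phenols with cinnamyl alcohols to 2-arylchromans and the IDPi-catalysed enantioselective intramolecular hydroalkoxylation of alkenols, whose combination on a phenol/styrene pair has not been shown. Each pyran ring closes by a 6-endo-trig Markovnikov hydroalkoxylation (C–O bond) that follows an intermolecular electrophilic aromatic substitution (C–C bond). Both new stereocentres (C2 of each flavan) are remote from each other and are set by the catalyst alone, the acid enantiomer being the one that delivers O1 to the face giving S; two independent catalyst-controlled events should also deplete the mirror-image (R,R) product statistically, the mixed diastereomers being removable by chromatography. The step needs regioselectivity in the C-alkylation and in the choice of phenol, and the substrate secures both: bromine occupies the only other nucleophilic carbons (future C6 of the 8-linked flavan and C8 of the 6-linked flavan), each cinnamylated carbon has OMe on one side and exactly one OH on the other, and after cyclisation no aromatic CH remains, so excess cinnamyl alcohol cannot over-alkylate.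

Step 7
Reactants: 12 (2S)-6-bromo-8-{[(2S)-8-bromo-7-hydroxy-5-methoxy-2-phenyl-3,4-dihydro-2H-chromen-6-yl]methyl}-5-methoxy-2-phenyl-3,4-dihydro-2H-chromen-7-ol
Product: 13 (2S)-8-{[(2S)-7-hydroxy-5-methoxy-2-phenyl-3,4-dihydro-2H-chromen-6-yl]methyl}-5-methoxy-2-phenyl-3,4-dihydro-2H-chromen-7-ol (target)
Conditions: H2 (1 atm), Pd/C (palladium on carbon), Et3N, EtOAc/MeOH, rt
Reagents that add atoms: none
Why: Palladium-catalysed hydrogenolysis (hydrodehalogenation) of the two aryl C–Br bonds in the presence of base should be much faster than cleavage of the benzylic C2–O bonds at 1 atm and room temperature and does not touch the stereocentres.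

Compound list
1 | 5-methoxybenzene-1,3-diol (5-methoxyresorcinol) | COc1cc(O)cc(O)c1 | starting material
2 | 1-methoxy-3,5-bis(methoxymethoxy)benzene | COCOc1cc(OC)cc(OCOC)c1 | intermediate
3 | [4-methoxy-2,6-bis(methoxymethoxy)phenyl]lithium | [Li]c1c(OCOC)cc(OC)cc1OCOC | intermediate (not isolated)
4 | 2-bromo-5-methoxy-1,3-bis(methoxymethoxy)benzene | COCOc1cc(OC)cc(OCOC)c1Br | intermediate
5 | 2-bromo-5-methoxybenzene-1,3-diol | COc1cc(O)c(Br)c(O)c1 | intermediate
6 | 2,6-dihydroxy-4-methoxybenzaldehyde | COc1cc(O)c(C=O)c(O)c1 | starting material
7 | 3-bromo-2,6-dihydroxy-4-methoxybenzaldehyde | COc1cc(O)c(C=O)c(O)c1Br | intermediate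
8 | 4-bromo-2-(hydroxymethyl)-5-methoxybenzene-1,3-diol | COc1cc(O)c(CO)c(O)c1Br | intermediate (not isolated)
9 | 4-bromo-2-[(3-bromo-2,4-dihydroxy-6-methoxyphenyl)methyl]-5-methoxybenzene-1,3-diol | COc1cc(O)c(Cc2c(OC)cc(O)c(Br)c2O)c(O)c1Br | intermediate
10 | (E)-3-phenylprop-2-en-1-ol (cinnamyl alcohol) | OC/C=C/c1ccccc1 | starting material
11 | 4-bromo-2-({3-bromo-2,4-dihydroxy-6-methoxy-5-[(E)-3-phenylprop-2-enyl]phenyl}methyl)-5-methoxy-6-[(E)-3-phenylprop-2-enyl]benzene-1,3-diol | COc1c(C/C=C/c2ccccc2)c(O)c(Cc2c(OC)c(C/C=C/c3ccccc3)c(O)c(Br)c2O)c(O)c1Br | intermediate (not isolated)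
12 | (2S)-6-bromo-8-{[(2S)-8-bromo-7-hydroxy-5-methoxy-2-phenyl-3,4-dihydro-2H-chromen-6-yl]methyl}-5-methoxy-2-phenyl-3,4-dihydro-2H-chromen-7-ol | COc1c(Br)c(O)c(Cc2c(O)c(Br)c3c(c2OC)CC[C@@H](c2ccccc2)O3)c2c1CC[C@@H](c1ccccc1)O2 | intermediate
13 | (2S)-8-{[(2S)-7-hydroxy-5-methoxy-2-phenyl-3,4-dihydro-2H-chromen-6-yl]methyl}-5-methoxy-2-phenyl-3,4-dihydro-2H-chromen-7-ol | COc1cc(O)c(Cc2c(O)cc3c(c2OC)CC[C@@H](c2ccccc2)O3)c2c1CC[C@@H](c1ccccc1)O2 | target

Total steps: 7. Longest linear sequence: 6 steps (steps 1, 2, 3, 5, 6, 7); step 4 prepares the second fragment.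

Steps most likely to fail

Step 6. The facial discrimination in the ion pair may be weak, giving low enantio- and diastereoselectivity. The strong acid may also cleave or scramble the diarylmethane by retro-Friedel–Crafts ipso-protonation, and reversible ionisation of the C2–O bond may erode the configuration once it is set. The fallback sets out from 9 and comes back at 12, using known chemistry and forming the two bonds of each ring in separate operations. Double Friedel–Crafts conjugate addition of 9 to 1-phenylprop-2-en-1-one (phenyl vinyl ketone, C=CC(=O)c1ccccc1; BF3·OEt2, CH2Cl2) should give the bis(3-oxo-3-phenylpropyl) diarylmethane F1. Reduction of both ketones with BH3·SMe2 and (S)-2-methyl-CBS-oxazaborolidine should give the (R,R)-bis(3-hydroxy-3-phenylpropyl) diol F2. Double intramolecular Mitsunobu etherification (PPh3, DIAD, THF) by the phenol ortho to each side chain then closes both pyran rings with inversion, giving the (S,S) compound 12.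

Step 5. Residual hydride may reduce the o-quinone methide to the methylarene, the o-quinone methide may condense with its own precursor, and 5 or the product may be benzylated a second time. The fallback sets out from 7 and comes back at 9. Reductive amination of 7 with morpholine (NaBH(OAc)3, ClCH2CH2Cl) should give the isolable Mannich base 4-bromo-5-methoxy-2-(morpholin-4-ylmethyl)benzene-1,3-diol F3. Heating F3 with excess 5 in toluene releases the o-quinone methide slowly by loss of morpholine, in the absence of any hydride, and its capture at C4 of 5 gives 9.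

Step 4. Over-bromination of the very electron-rich ring and ipso-attack at the formyl-bearing carbon with loss of the aldehyde may compete. The fallback sets out from 6 and comes back at 7. Acetylation of both phenols (Ac2O, pyridine) should give 2-formyl-5-methoxy-1,3-phenylene diacetate F4, whose ring is activated essentially only by OMe. Bromination ortho to OMe (NBS, CF3CO2H) should then stop cleanly at 4-bromo-2-formyl-5-methoxy-1,3-phenylene diacetate F5, and methanolysis of the acetates (K2CO3, MeOH) gives 7.

Further compounds
F1 | step 6 | bis-ketone: 9 carrying a 3-oxo-3-phenylpropyl group on each former aromatic CH | COc1c(CCC(=O)c2ccccc2)c(O)c(Cc2c(OC)c(CCC(=O)c3ccccc3)c(O)c(Br)c2O)c(O)c1Br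
F2 | step 6 | (R,R)-diol: 9 carrying a (3R)-3-hydroxy-3-phenylpropyl group on each former aromatic CH | COc1c(CC[C@@H](O)c2ccccc2)c(O)c(Cc2c(OC)c(CC[C@@H](O)c3ccccc3)c(O)c(Br)c2O)c(O)c1Br
F3 | step 5 | 4-bromo-5-methoxy-2-(morpholin-4-ylmethyl)benzene-1,3-diol | COc1cc(O)c(CN2CCOCC2)c(O)c1Br
F4 | step 4 | 2-formyl-5-methoxy-1,3-phenylene diacetate | COc1cc(OC(C)=O)c(C=O)c(OC(C)=O)c1
F5 | step 4 | 4-bromo-2-formyl-5-methoxy-1,3-phenylene diacetate | COc1cc(OC(C)=O)c(C=O)c(OC(C)=O)c1Br
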